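## Retrosynthetic overview

1. Target 16 ⇒ flav-2-ene 15. The only stereocentre, C2, is made last by enantioselective addition of H2 across C2=C3 of an achiral enol ether.
2. Feature used: C2 of ring C is bonded to O1 (on C8a of ring A) and to C1' of ring B. The carbonyl carbon of the 3,4,5-trimethoxybenzoate of the ring A phenol has the same two bonds. C2=C3 is therefore cut back to that ester C=O plus a phosphorus ylide at C3 (salt 12).
3. 12 ⇒ bromide 11 ⇒ alcohol 9 ⇒ allyl ester 7. C4 and C3 are the two inner carbons of an allyl group trimmed by ozonolysis. The ozonide is reduced with BH3·SMe2 so that no alkoxide can pull the aroyl group off O1.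
4. 7 ⇒ allylphenol 5 + acid chloride 6. 5 ⇒ phenol 1 + allyl bromide 2 by O-allylation and Claisen rearrangement to the one free ortho carbon (future C4a).
5. Ring order: rings A and B are bought, and ring C is the only ring closed (step 7).

Key step: step 7

Assumption: the quadrant model of iridium phosphine-oxazoline catalysts (C3–H in the quadrant blocked by the oxazoline substituent, as for aryl/H-cis trisubstituted alkenes) points to the (R)-ligand for hydrogen delivery to the Re face of C2. The sense is to be confirmed on a test scale by chiral HPLC and sign of rotation, and the (S)-ligand is used if it proves opposite.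

## Route

Step 1
Reactants: 1 2,3-dimethoxyphenol; 2 allyl bromide
Product: 3 1-(allyloxy)-2,3-dimethoxybenzene
Conditions: K2CO3, acetone, reflux
Reagents that add atoms: allyl bromide (2), C=CCBr
Why: Williamson ether synthesis, in which the phenoxide formed by K2CO3 displaces bromide from the allylic halide by SN2 and O-alkylation prevails in acetone.

Step 2
Reactants: 3 1-(allyloxy)-2,3-dimethoxybenzene
Product: 5 6-allyl-2,3-dimethoxyphenol, via dienone 4 (not isolated)
Conditions: N,N-diethylaniline, 200 °C, N2
Reagents that add atoms: none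
Why: Aromatic Claisen rearrangement, in which the [3,3] shift ends at the only ortho carbon that bears hydrogen (the other carries OMe) and dienone 4 tautomerises to the phenol.

Step 3
Reactants: 5 6-allyl-2,3-dimethoxyphenol; 6 3,4,5-trimethoxybenzoyl chloride
Product: 7 6-allyl-2,3-dimethoxyphenyl 3,4,5-trimethoxybenzoate
Conditions: Et3N, DMAP (cat.), CH2Cl2, 0 °C → rt
Reagents that add atoms: 3,4,5-trimethoxybenzoyl chloride (6), COc1cc(C(=O)Cl)cc(OC)c1OC
Why: DMAP-catalysed O-acylation of a hindered phenol with an acid chloride, which brings in C2 and ring B and also lowers the reactivity of ring A toward ozone.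

Step 4
Reactants: 7 6-allyl-2,3-dimethoxyphenyl 3,4,5-trimethoxybenzoate
Product: 9 6-(2-hydroxyethyl)-2,3-dimethoxyphenyl 3,4,5-trimethoxybenzoate, via ozonide 8 (not isolated)
Conditions: O3, CH2Cl2, −78 °C (Sudan Red 7B end point), N2 purge; BH3·SMe2, −78 °C → rt; MeOH quench, aq NH4Cl; used at once
Reagents that add atoms: ozone, [O-][O+]=O
Why: Ozonolysis (Criegee mechanism) of a monosubstituted alkene that reacts far faster with O3 than either arene, followed by the known non-basic reduction of ozonides to alcohols with BH3·SMe2, which releases the primary alcohol from a borate instead of an alkoxide (so the aroyl group stays on O1) and leaves aryl esters alone at room temperature.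

Step 5
Reactants: 9 6-(2-hydroxyethyl)-2,3-dimethoxyphenyl 3,4,5-trimethoxybenzoate; 10 triphenylphosphine
Product: 11 6-(2-bromoethyl)-2,3-dimethoxyphenyl 3,4,5-trimethoxybenzoate
Conditions: CBr4, PPh3 (10), CH2Cl2, 0 °C
Reagents that add atoms: carbon tetrabromide, BrC(Br)(Br)Br
Why: Appel reaction, in which the primary hydroxyl is activated at phosphorus and displaced by bromide under essentially neutral conditions that the aryl ester and methyl ethers tolerate.

Step 6
Reactants: 11 6-(2-bromoethyl)-2,3-dimethoxyphenyl 3,4,5-trimethoxybenzoate; 10 triphenylphosphine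
Product: 12 [2-(3,4-dimethoxy-2-{[(3,4,5-trimethoxyphenyl)carbonyl]oxy}phenyl)ethyl]triphenylphosphonium bromide
Conditions: PPh3 (10), MeCN, reflux; precipitation with Et2O; drying by toluene azeotrope
Reagents that add atoms: triphenylphosphine (10), c1ccc(cc1)P(c1ccccc1)c1ccccc1
Why: SN2 quaternisation of PPh3 by a primary 2-arylethyl bromide, a standard phosphonium salt preparation that needs no base and so leaves the ester in place.

Step 7
Reactants: 12 [2-(3,4-dimethoxy-2-{[(3,4,5-trimethoxyphenyl)carbonyl]oxy}phenyl)ethyl]triphenylphosphonium bromide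
Product: 15 7,8-dimethoxy-2-(3,4,5-trimethoxyphenyl)-4H-chromene, via ylide 13 (not isolated), via oxaphosphetane 14 (not isolated)
Conditions: KN(SiMe3)2 (1.05 equiv, added slowly), THF (0.02 M), −78 °C → rt; pH 7 phosphate buffer; Et3N-deactivated SiO2
Reagents that add atoms: none
Why: KN(SiMe3)2 removes a proton from C3 next to phosphorus to give the non-stabilised ylide 13, whose C3 adds to the ester carbonyl carbon (future C2) reached through C4–C4a–C8a–O1; without lithium salts this is a [2+2] addition to oxaphosphetane 14, which cycloreverts to Ph3PO and the C2=C3 enol ether. The closest known reaction type is the intramolecular Wittig olefination of aryl esters, established for 2-substituted benzofurans from (2-acyloxybenzyl)phosphonium salts and for 2-substituted 4H-chromenes from [2-(2-acyloxyphenyl)ethyl]phosphonium salts. Ring C closes in a 6-exo-trig mode, since C3 attacks C2 while the C=O bond lies outside the forming ring O1–C2–C3–C4–C4a–C8a. No stereocentre remains in 15, because the two created in 14 are lost on cycloreversion. Olefination must beat aroyl transfer to C3 with release of the ring A phenoxide, elimination of PPh3 across C3–C4 and intermolecular acylation; the ortho two-carbon tether (high effective molarity), the potassium counter-ion (no long-lived betaine alkoxide), the much higher acidity of C3–H than of C4–H and the dilution are what should secure this. The Wittig mechanism fixes the double bond at C2=C3, and the near-stoichiometric base, buffered work-up and base-washed silica should keep it from shifting to C3=C4 or being hydrolysed.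

Step 8
Reactants: 15 7,8-dimethoxy-2-(3,4,5-trimethoxyphenyl)-4H-chromene
Product: 16 (2S)-7,8-dimethoxy-2-(3,4,5-trimethoxyphenyl)chromane [(2S)-7,8,3',4',5'-pentamethoxyflavan]
Conditions: H2 (50 bar), [Ir(cod)(L)]B[3,5-(CF3)2C6H3]4 (1–2 mol %; monovalent iridium; cod = 1,5-cyclooctadiene; L = (R)-4-tert-butyl-2-[2-(diphenylphosphanyl)phenyl]-4,5-dihydro-1,3-oxazole), dry CH2Cl2, rt
Reagents that add atoms: none
Why: Iridium-catalysed asymmetric hydrogenation of a trisubstituted aryl enol ether, a reaction type known for 2-aryl-4H-chromenes, in which the alkene binds with C3–H in the quadrant blocked by the oxazoline tert-butyl group, both hydrogens add syn to the Re face of C2 (O1 > C1' > C3) so that the ligand alone sets (2S), and the homogeneous catalyst leaves the arenes, the methyl ethers and the benzylic C2–O1 bond untouched.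

## Compound list

1 | 2,3-dimethoxyphenol | COc1cccc(O)c1OC | starting material
2 | allyl bromide | C=CCBr | starting material
3 | 1-(allyloxy)-2,3-dimethoxybenzene | C=CCOc1cccc(OC)c1OC | intermediate
4 | 6-allyl-2,3-dimethoxycyclohexa-2,4-dien-1-one (racemic, not isolated) | C=CCC1C=CC(OC)=C(OC)C1=O | intermediate
5 | 6-allyl-2,3-dimethoxyphenol | C=CCc1ccc(OC)c(OC)c1O | intermediate
6 | 3,4,5-trimethoxybenzoyl chloride | COc1cc(C(=O)Cl)cc(OC)c1OC | starting material
7 | 6-allyl-2,3-dimethoxyphenyl 3,4,5-trimethoxybenzoate | COc1cc(C(=O)Oc2c(CC=C)ccc(OC)c2OC)cc(OC)c1OC | intermediate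
8 | 2,3-dimethoxy-6-[(1,2,4-trioxolan-3-yl)methyl]phenyl 3,4,5-trimethoxybenzoate (racemic, not isolated) | COc1cc(C(=O)Oc2c(CC3OCOO3)ccc(OC)c2OC)cc(OC)c1OC | intermediate
9 | 6-(2-hydroxyethyl)-2,3-dimethoxyphenyl 3,4,5-trimethoxybenzoate | COc1cc(C(=O)Oc2c(CCO)ccc(OC)c2OC)cc(OC)c1OC | intermediate
10 | triphenylphosphine | c1ccc(cc1)P(c1ccccc1)c1ccccc1 | starting material
11 | 6-(2-bromoethyl)-2,3-dimethoxyphenyl 3,4,5-trimethoxybenzoate | COc1cc(C(=O)Oc2c(CCBr)ccc(OC)c2OC)cc(OC)c1OC | intermediate
12 | [2-(3,4-dimethoxy-2-{[(3,4,5-trimethoxyphenyl)carbonyl]oxy}phenyl)ethyl]triphenylphosphonium bromide | COc1cc(C(=O)Oc2c(CC[P+](c3ccccc3)(c3ccccc3)c3ccccc3)ccc(OC)c2OC)cc(OC)c1OC.[Br-] | intermediate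
13 | 2,3-dimethoxy-6-[2-(triphenyl-λ5-phosphanylidene)ethyl]phenyl 3,4,5-trimethoxybenzoate (ylide, not isolated) | COc1cc(C(=O)Oc2c(CC=P(c3ccccc3)(c3ccccc3)c3ccccc3)ccc(OC)c2OC)cc(OC)c1OC | intermediate
14 | 1,2λ5-oxaphosphetane fused across C2–C3 of 7,8-dimethoxy-2-(3,4,5-trimethoxyphenyl)chromane, with PPh3 on C3 and P–O on C2 (racemic, the cis fusion being the only one possible, not isolated) | COc1cc(C23Oc4c(OC)c(OC)ccc4CC2P(c2ccccc2)(c2ccccc2)(c2ccccc2)O3)cc(OC)c1OC | intermediate
15 | 7,8-dimethoxy-2-(3,4,5-trimethoxyphenyl)-4H-chromene | COc1cc(C2=CCc3ccc(OC)c(OC)c3O2)cc(OC)c1OC | intermediate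
16 | (2S)-7,8-dimethoxy-2-(3,4,5-trimethoxyphenyl)chromane | COc1cc([C@@H]2CCc3ccc(OC)c(OC)c3O2)cc(OC)c1OC | target

## Step count and risks

Total step count: 8. Longest linear sequence: 8 steps (1 → 16).

**Step 7.**
- What may go wrong: the aroyl group may pass to the ylide carbon with release of the ring A phenoxide instead of oxygen passing to phosphorus. PPh3 may be eliminated across C3–C4. Excess base may shift the new double bond into conjugation with ring A.
- Fallback: it sets out from 7 and comes back at 15.
- The ester carbonyl of 7 is methylenated with Cp2TiMe2 (toluene, 75 °C). This reaction is known for aryl benzoates and gives 1-allyl-3,4-dimethoxy-2-{[1-(3,4,5-trimethoxyphenyl)ethenyl]oxy}benzene F1.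
- Ring-closing metathesis between the new C2=CH2 unit and the allyl group follows, with the second-generation Grubbs catalyst RuCl2(=CHPh)(PCy3)(SIMes) in toluene at 70 °C. It forms the same C2=C3 bond and ring C.

**Step 8.**
- What may go wrong: facial selectivity may be insufficient on this heavily methoxylated substrate. The acidic iridium hydrides may also hydrolyse or oligomerise the enol ether before hydrogen is delivered.
- Fallback: it sets out from 15 and comes back at 16.
- The enol ether is hydrolysed on purpose (dilute HCl, THF/H2O, rt) to 3-(2-hydroxy-3,4-dimethoxyphenyl)-1-(3,4,5-trimethoxyphenyl)propan-1-one F2.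
- Noyori-type transfer hydrogenation with RuCl(p-cymene)[(R,R)-TsDPEN] in HCO2H/Et3N should give 6-[(3R)-3-hydroxy-3-(3,4,5-trimethoxyphenyl)propyl]-2,3-dimethoxyphenol F3.
- Intramolecular Mitsunobu etherification (PPh3 10, DIAD, THF, 0 °C) closes O1–C2 with inversion to the (2S)-flavan 16.

**Step 4.**
- What may go wrong: ozone may attack the dimethoxylated ring A. The ozonide may be reduced only sluggishly. The aroyl group may migrate from O1 to the new primary hydroxyl during work-up or storage.
- Fallback: it sets out from 5 and comes back at 12. It uses no ozone and adds the ester only after the salt is made.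
- 5 is benzylated (BnBr, K2CO3, DMF) to 1-allyl-2-(benzyloxy)-3,4-dimethoxybenzene F4.
- Lemieux–Johnson cleavage (OsO4 cat., NaIO4, 2,6-lutidine, dioxane/H2O) gives [2-(benzyloxy)-3,4-dimethoxyphenyl]acetaldehyde F5.
- NaBH4 in MeOH gives 2-[2-(benzyloxy)-3,4-dimethoxyphenyl]ethanol F6.
- Appel bromination (CBr4, PPh3 10) gives 2-(benzyloxy)-1-(2-bromoethyl)-3,4-dimethoxybenzene F7.
- Heating with PPh3 10 in MeCN gives {2-[2-(benzyloxy)-3,4-dimethoxyphenyl]ethyl}triphenylphosphonium bromide F8.
- Hydrogenolysis (H2, Pd/C, MeOH) frees the phenol in [2-(2-hydroxy-3,4-dimethoxyphenyl)ethyl]triphenylphosphonium bromide F9.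
- O-aroylation with 6 (Et3N, CH2Cl2, 0 °C, aqueous NaBr wash) gives 12.

## Further compounds

F1 | step 7 | 1-allyl-3,4-dimethoxy-2-{[1-(3,4,5-trimethoxyphenyl)ethenyl]oxy}benzene | COc1cc(C(=C)Oc2c(CC=C)ccc(OC)c2OC)cc(OC)c1OC
F2 | step 8 | 3-(2-hydroxy-3,4-dimethoxyphenyl)-1-(3,4,5-trimethoxyphenyl)propan-1-one | COc1cc(C(=O)CCc2ccc(OC)c(OC)c2O)cc(OC)c1OC
F3 | step 8 | 6-[(3R)-3-hydroxy-3-(3,4,5-trimethoxyphenyl)propyl]-2,3-dimethoxyphenol | COc1cc([C@H](O)CCc2ccc(OC)c(OC)c2O)cc(OC)c1OC
F4 | step 4 | 1-allyl-2-(benzyloxy)-3,4-dimethoxybenzene | C=CCc1ccc(OC)c(OC)c1OCc1ccccc1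
F5 | step 4 | [2-(benzyloxy)-3,4-dimethoxyphenyl]acetaldehyde | O=CCc1ccc(OC)c(OC)c1OCc1ccccc1
F6 | step 4 | 2-[2-(benzyloxy)-3,4-dimethoxyphenyl]ethanol | OCCc1ccc(OC)c(OC)c1OCc1ccccc1
F7 | step 4 | 2-(benzyloxy)-1-(2-bromoethyl)-3,4-dimethoxybenzene | BrCCc1ccc(OC)c(OC)c1OCc1ccccc1
F8 | step 4 | {2-[2-(benzyloxy)-3,4-dimethoxyphenyl]ethyl}triphenylphosphonium bromide | COc1ccc(CC[P+](c2ccccc2)(c2ccccc2)c2ccccc2)c(OCc2ccccc2)c1OC.[Br-]
F9 | step 4 | [2-(2-hydroxy-3,4-dimethoxyphenyl)ethyl]triphenylphosphonium bromide | COc1ccc(CC[P+](c2ccccc2)(c2ccccc2)c2ccccc2)c(O)c1OC.[Br-]
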